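The choice at 30 min in this flask lies between leaving it, pulling target out, adding substrate and warming, and it hangs on what kind of stop the readings show.

| flask | substrate | reagent in the second phase | temperature | remark | time | volume of the second phase over the first |
|---|---|---|---|---|---|---|
| north-east | 0.050 M | 2 equiv | −20 °C | the very flask that is asked about, followed so far |  |  |
| flask | 0.050 M | 2.00 equiv | −20 °C |  | 30 min | 1.0 |

- north-east (time / min: target / %, substrate / %): 2.50: 33.7, 5.4; 5.00: 12.7, 0.6; 8.00: 9.3, 0; 10.0: 9.1, 0; 12.0: 9.1, 0.1; 15.0: 9.6, 0; 20.0: 9.5, 0

(scatter of a reading: 0.5 percentage points)

- summer: change nothing and wait 15 min more
- autumn: at 30 min take out 90 % of the target then present, then wait 15 min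
- noon: at 30 min add substrate, 50.0 % of the amount charged, then wait 15 min
- midnight: at 30 min raise the temperature by 15 K, then wait 15 min

1. target, in percent of the substrate first charged, at 30 min
2. the remedy with the largest gain of target, or "none" below 2 percentage points (summer / autumn / noon / midnight / none)
3. target present, with what was taken out counted in, in percent of the substrate first charged, after summer
4. target present, with what was taken out counted in, in percent of the substrate first charged, after autumn

- in the second phase: reagent in the second phase; everything else is in the first
- charges count per volume of the first phase; a concentration in a rate is the amount of a species over the volume of its own phase; every rate counts per litre of the first phase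
- what is taken out of target is counted as made
- the numbers in the tables scatter with a standard deviation of 0.5 percentage points
- the earlier runs hold the two phases in the same ratio of volumes as the flask asked about
- the earlier runs do not show what temperature does; that part of a forecast is a guess
- additions bring no volume worth counting

Target falls from 33.7 % at 2.50 min to 12.7 % at 5.00 min, then stands at a mean of 9.32 % from 8.00 min on, and the gap to that level closes with a read time constant τ of 1.27 min. A lag that ends above zero suggests a way back, so this reckoning treats the stop as a balance of two flows, thermodynamic control, although a frozen target fits the same readings. The quantity to carry is the stop ratio S, the charged substrate that has gone past target over the target left at the stop: 9.73. On this reckoning, at 2.50 min the flow out of target stood to the flow back as 5.38, which is S times the target read then over the substrate already past target, and that comparison drifts to one as target falls. The further 15 min is far longer than τ, so this reckoning expects summer to hold the flask at 9.32 %. Autumn should let what remains relax to the same share, one part in S plus one, giving 16.9 % with the removed target counted, a gain larger than the margin of 2 percentage points. Noon hangs on reagent that no reading shows, and warming on a temperature response that no run shows, so the next run should take target out and try warming as a guess.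

The forecast differs on autumn, giving 9.3 % now, 9.3 % after summer, 9.3 % after autumn and none as the remedy, on the ground that “The target is then frozen.”

The flask gives 8.93 % at 30 min, and these equations ran in it:

    reagent in the reaction phase ⇌ reagent in the second phase, rate k1*([reagent in the reaction phase] - [reagent in the second phase]/K1) per volume of the first phase (partition coefficient = 0.550, kL = 0.00395 s⁻¹)
    substrate + reagent in the reaction phase → target (k = 2.72 M⁻¹ s⁻¹, Ea = 41.0 kJ mol⁻¹)
    substrate + target → side product (k = 0.0112 M⁻¹ s⁻¹, Ea = 44.0 kJ mol⁻¹)
    2 reagent in the reaction phase → self-condensation product (k = 0.134 M⁻¹ s⁻¹, Ea = 37.0 kJ mol⁻¹)
    target ⇌ isomer of the product (K = 10.0, k = 0.0133 s⁻¹, Ea = 74.0 kJ mol⁻¹, ΔH = −66.0 kJ mol⁻¹)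
    (constants at −20 °C)

Summer leaves 8.93 %, autumn gives 16.2 % against the 16.9 % reckoned, and the best remedy is midnight, whose gain of 27 points is larger than those of autumn, 7.3 points, and noon, 0.78 points. At 30 min the flask holds 89.3 % isomer of the product beside its target. The repeat at −5 °C, with 35.5 % target, has a ratio counted as S was of 1.82, lower than the 9.73 read at −20 °C.

(The numbers in the tables are simulated for an exercise, and the scatter is random.)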